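The 1H‑isochromen‑8‑one core is cut at C1–C8a and O2–C3. The C1H2–O2 unit lies between C8a, the α‑carbon of the ring A enone, and C3, so the pyran ring is the formal [4+2] adduct of a hydroxymethyl unit with the C8a=C4a–C4≡C3 enyne. In one flask, Stille–Kosugi hydroxymethylation of C8a–Br forms C1–C8a and gold‑catalysed 6‑endo‑dig hydroalkoxylation of the alkyne forms O2–C3. The precursor is a 2‑bromo‑3‑enynyl cyclohexenone that already carries the (6S,7S) carbinols and the aryl ester. Ring A comes from (S)‑carvone; the side chain is carried as an allylic alcohol and oxidised at the end.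

Key step: step 13

Remark: ring atoms are numbered as in 1H‑isochromene (C1, O2, C3, C4, C4a, C5–C8, C8a); ArCO stands for 2‑methoxy‑3,4‑bis(methoxymethoxy)‑6‑methylbenzoyl; the cyclic 1,3‑dione intermediates are drawn as one tautomer each, and the peroxy‑bearing carbon of the two ozonolysis intermediates is an epimer mixture that is lost in the same step.

Step 1
Reactants: 1 2,3,4-trimethoxy-6-methylbenzaldehyde
Product: 2 2,3,4-trihydroxy-6-methylbenzaldehyde
Conditions: BBr3, CH2Cl2, −78 °C to rt; then H2O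
Reagents that add atoms: none
Why: Lewis‑acid ether cleavage, in which BBr3 complexes each aryl methyl ether and bromide removes the methyl group by SN2 attack, should free all three phenols while the hindered aldehyde survives.

Step 2
Reactants: 2 2,3,4-trihydroxy-6-methylbenzaldehyde
Product: 3 2-hydroxy-3,4-bis(methoxymethoxy)-6-methylbenzaldehyde
Conditions: MOMCl (2.1 equiv), iPr2NEt, CH2Cl2, 0 °C
Reagents that add atoms: chloromethyl methyl ether, COCCl
Why: Williamson‑type O‑alkylation should be regioselective because the 2‑hydroxyl is locked in a hydrogen bond to the formyl group, so the 4‑ and 3‑hydroxyls are protected first.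

Step 3
Reactants: 3 2-hydroxy-3,4-bis(methoxymethoxy)-6-methylbenzaldehyde
Product: 4 2-methoxy-3,4-bis(methoxymethoxy)-6-methylbenzaldehyde
Conditions: MeI, K2CO3, DMF, 40 °C
Reagents that add atoms: iodomethane, CI
Why: Williamson methylation of the remaining chelated phenol under forcing carbonate conditions fixes the 2‑methoxy group of the acid part.

Step 4
Reactants: 4 2-methoxy-3,4-bis(methoxymethoxy)-6-methylbenzaldehyde
Product: 5 2-methoxy-3,4-bis(methoxymethoxy)-6-methylbenzoic acid (ArCO2H)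
Conditions: NaClO2, NaH2PO4, 2-methyl-2-butene, t-BuOH/H2O, rt
Reagents that add atoms: sodium chlorite, [Na+].[O-]Cl=O
Why: Pinnick oxidation should convert the hindered aldehyde into the acid under buffered conditions that spare the acetals, with 2‑methyl‑2‑butene trapping hypochlorite before it chlorinates the electron‑rich ring.

Step 5
Reactants: 6 (S)-(+)-carvone
Product: 9 (5S)-5-acetoxy-2-methylcyclohex-2-en-1-one, via methoxy hydroperoxide 7 (not isolated), via peroxyacetate 8 (not isolated)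
Conditions: O3, CH2Cl2/MeOH, −78 °C; then Ac2O, Et3N, DMAP (cat.), −78 °C to rt
Reagents that add atoms: ozone, [O-][O+]=O; methanol, CO
Why: Ozonolysis of the electron‑rich isopropenyl group in methanol followed by Criegee rearrangement of the peracetate moves the ring carbon onto oxygen with retention, so the S centre of carvone becomes the S acetate and the electron‑poor enone is untouched.

Step 6
Reactants: 9 (5S)-5-acetoxy-2-methylcyclohex-2-en-1-one
Product: 10 (2S,3S,5S)-5-acetoxy-2,3-dihydroxy-2-methylcyclohexan-1-one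
Conditions: K2OsO2(OH)4 (2 mol%), (DHQ)2PHAL (5 mol%), NMO, acetone/H2O, 0 °C to rt
Reagents that add atoms: N-methylmorpholine N-oxide, C[N+]1([O-])CCOCC1; water, O
Why: Upjohn‑type catalytic osmylation is a concerted syn addition, so the two new C–O bonds must be cis, and attack on the face opposite the acetoxy group, reinforced by the (DHQ)2PHAL ligand whose mnemonic preference is the same face, should set both new centres as S; the minor diastereomer is removed by chromatography before the acetoxy‑bearing centre is destroyed.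

Step 7
Reactants: 5 2-methoxy-3,4-bis(methoxymethoxy)-6-methylbenzoic acid; 10 (2S,3S,5S)-5-acetoxy-2,3-dihydroxy-2-methylcyclohexan-1-one
Product: 12 (1S,2S,5S)-5-acetoxy-2-hydroxy-2-methyl-3-oxocyclohexyl ester of ArCO2H, via acid chloride 11 (not isolated)
Conditions: 5, 1-chloro-N,N,2-trimethylprop-1-en-1-amine, CH2Cl2, 0 °C to rt; then 10, pyridine, DMAP (cat.), 0 °C to rt
Reagents that add atoms: none
Why: DMAP‑catalysed acylation through the acid chloride, made under neutral conditions that spare the MOM acetals, should select the secondary hydroxyl over the far more hindered tertiary one, and the hindered benzoate then also protects that oxygen.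

Step 8
Reactants: 12 (1S,2S,5S)-5-acetoxy-2-hydroxy-2-methyl-3-oxocyclohexyl ester of ArCO2H
Product: 13 (1S,2S,5S)-2,5-dihydroxy-2-methyl-3-oxocyclohexyl ester of ArCO2H
Conditions: K2CO3 (0.2 equiv), MeOH, −10 °C
Reagents that add atoms: none
Why: Zemplén‑type methanolysis should remove the unhindered secondary acetate while the di‑ortho‑substituted benzoate is too hindered to transesterify, and the low temperature keeps E1cB loss of acetate slow.

Step 9
Reactants: 13 (1S,2S,5S)-2,5-dihydroxy-2-methyl-3-oxocyclohexyl ester of ArCO2H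
Product: 14 (1S,2S)-2-hydroxy-2-methyl-3,5-dioxocyclohexyl ester of ArCO2H
Conditions: Dess–Martin periodinane (1.1 equiv), NaHCO3, CH2Cl2, 0 °C to rt
Reagents that add atoms: none
Why: Dess–Martin oxidation of the secondary alcohol should give the cyclic 1,3‑dione under buffered, non‑basic conditions, the tertiary alcohol being inert.

Step 10
Reactants: 14 (1S,2S)-2-hydroxy-2-methyl-3,5-dioxocyclohexyl ester of ArCO2H
Product: 15 (1S,6S)-4-bromo-3,6-dihydroxy-6-methyl-5-oxocyclohex-3-en-1-yl ester of ArCO2H (enol form of the 2-bromo-1,3-dione)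
Conditions: NBS (1.0 equiv), CH2Cl2, 0 °C
Reagents that add atoms: N-bromosuccinimide, O=C1CCC(=O)N1Br
Why: Electrophilic bromination of the dione enol should occur at once at the doubly activated carbon between the carbonyl groups (the later C8a), far faster than at the protected arene.

Step 11
Reactants: 15 (1S,6S)-4-bromo-3,6-dihydroxy-6-methyl-5-oxocyclohex-3-en-1-yl ester of ArCO2H
Product: 16 (1S,6S)-4-bromo-6-hydroxy-6-methyl-5-oxo-3-[(trifluoromethanesulfonyl)oxy]cyclohex-3-en-1-yl ester of ArCO2H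
Conditions: Tf2O (1.05 equiv), iPr2NEt, CH2Cl2, −78 °C
Reagents that add atoms: trifluoromethanesulfonic anhydride, O=S(=O)(OS(=O)(=O)C(F)(F)F)C(F)(F)F
Why: O‑sulfonylation of the bromo‑dione enolate should take place at the less hindered oxygen remote from the quaternary carbinol, whose hydroxyl also holds the neighbouring carbonyl in a hydrogen bond, so the ketone stays next to the carbinol.

Step 12
Reactants: 16 (1S,6S)-4-bromo-6-hydroxy-6-methyl-5-oxo-3-[(trifluoromethanesulfonyl)oxy]cyclohex-3-en-1-yl ester of ArCO2H; 17 (E)-pent-2-en-4-yn-1-ol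
Product: 18 (1S,6S)-4-bromo-6-hydroxy-3-[(E)-5-hydroxypent-3-en-1-yn-1-yl]-6-methyl-5-oxocyclohex-3-en-1-yl ester of ArCO2H
Conditions: PdCl2(PPh3)2 (3 mol%), CuI (6 mol%), iPr2NEt, THF, 0 °C to rt
Reagents that add atoms: none
Why: Sonogashira coupling should be chemoselective for the triflate, a vinylogous acyl triflate that undergoes oxidative addition much faster than the α‑bromide, and it leaves the E alkene of the enynol unchanged.

Step 13
Reactants: 18 (1S,6S)-4-bromo-6-hydroxy-3-[(E)-5-hydroxypent-3-en-1-yn-1-yl]-6-methyl-5-oxocyclohex-3-en-1-yl ester of ArCO2H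
Product: 20 (6S,7S)-7-hydroxy-3-[(E)-3-hydroxyprop-1-en-1-yl]-7-methyl-8-oxo-5,6,7,8-tetrahydro-1H-isochromen-6-yl ester of ArCO2H, via hydroxymethyl enynone 19 (not isolated)
Conditions: Bu3SnCH2OH (1.3 equiv), Pd2(dba)3 (2.5 mol%), AsPh3 (10 mol%), dioxane, 80 °C; then rt, Ph3PAuNTf2 (10 mol%), same flask
Reagents that add atoms: (tributylstannyl)methanol, OC[Sn](CCCC)(CCCC)CCCC
Why: Zerovalent palladium inserts into the C8a–Br bond of the α‑bromo enone, the hydroxymethyl group is transferred from tin and reductive elimination forms C1–C8a (Stille–Kosugi hydroxymethylation, known for α‑halo enones); the cationic monovalent gold complex then activates the C4≡C3 alkyne, the new primary hydroxyl O2 adds anti to gold at C3 and protodeauration gives the C3=C4 enol ether (gold‑catalysed cycloisomerisation of 2‑alkynyl benzylic and allylic alcohols to 1H‑isochromenes). The pyran ring closes in the 6‑endo‑dig mode. No stereocentre is formed and the S centres at C6 and C7 are not touched. The step needs 6‑endo over 5‑exo closure: C3 carries the electron‑rich hydroxypropenyl group, which stabilises positive charge in the gold π‑complex, whereas C4 is attached to the electron‑poor β‑carbon C4a of the enone, and only the 6‑endo product is the conjugated vinylogous ester O2–C3=C4–C4a=C8a–C8=O. Chemoselectivity is secured because the tertiary C7 hydroxyl and the E‑configured allylic hydroxyl cannot reach the alkyne, and the weakly binding arsine of the palladium stage should leave the gold catalyst active.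

Step 14
Reactants: 20 (6S,7S)-7-hydroxy-3-[(E)-3-hydroxyprop-1-en-1-yl]-7-methyl-8-oxo-5,6,7,8-tetrahydro-1H-isochromen-6-yl ester of ArCO2H
Product: 22 (E)-3-[(6S,7S)-6-(ArCO-oxy)-7-hydroxy-7-methyl-8-oxo-5,6,7,8-tetrahydro-1H-isochromen-3-yl]prop-2-enoic acid, via enal 21 (not isolated)
Conditions: TEMPO (10 mol%), PhI(OAc)2, CH2Cl2, rt; then t-BuOH/H2O, 2-methyl-2-butene, NaH2PO4, NaClO2, rt
Reagents that add atoms: sodium chlorite, [Na+].[O-]Cl=O
Why: TEMPO/PhI(OAc)2 oxidation should touch only the primary allylic alcohol, and the Pinnick stage takes the enal on to the acid without affecting the E alkene, the tertiary alcohol or the dienol ether.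

Step 15
Reactants: 22 (E)-3-[(6S,7S)-6-(ArCO-oxy)-7-hydroxy-7-methyl-8-oxo-5,6,7,8-tetrahydro-1H-isochromen-3-yl]prop-2-enoic acid
Product: 23 (E)-3-[(6S,7S)-6-[(3,4-dihydroxy-2-methoxy-6-methylbenzoyl)oxy]-7-hydroxy-7-methyl-8-oxo-5,6,7,8-tetrahydro-1H-isochromen-3-yl]prop-2-enoic acid (CNP0446308.3)
Conditions: TFA/CH2Cl2 (1:4), 0 °C to rt; aqueous work-up
Reagents that add atoms: none
Why: Acidolysis of the two aryl MOM acetals should free the catechol, while the esters, the tertiary alcohol and the vinylogous ester of the bicyclic core tolerate brief exposure to TFA.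

Compound list
1 | 2,3,4-trimethoxy-6-methylbenzaldehyde | COc1cc(C)c(C=O)c(OC)c1OC | starting material
2 | 2,3,4-trihydroxy-6-methylbenzaldehyde | Cc1cc(O)c(O)c(O)c1C=O | intermediate
3 | 2-hydroxy-3,4-bis(methoxymethoxy)-6-methylbenzaldehyde | COCOc1cc(C)c(C=O)c(O)c1OCOC | intermediate
4 | 2-methoxy-3,4-bis(methoxymethoxy)-6-methylbenzaldehyde | COCOc1cc(C)c(C=O)c(OC)c1OCOC | intermediate
5 | 2-methoxy-3,4-bis(methoxymethoxy)-6-methylbenzoic acid | COCOc1cc(C)c(C(=O)O)c(OC)c1OCOC | intermediate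
6 | (S)-(+)-carvone, (5S)-2-methyl-5-(prop-1-en-2-yl)cyclohex-2-en-1-one | O=C1C(C)=CC[C@H](C(C)=C)C1 | starting material
7 | (5S)-5-(1-hydroperoxy-1-methoxyethyl)-2-methylcyclohex-2-en-1-one | O=C1C(C)=CC[C@H](C(C)(OC)OO)C1 | intermediate
8 | O-acetyl derivative of 7 (peroxyacetate) | O=C1C(C)=CC[C@H](C(C)(OC)OOC(C)=O)C1 | intermediate
9 | (5S)-5-acetoxy-2-methylcyclohex-2-en-1-one | O=C1C(C)=CC[C@H](OC(C)=O)C1 | intermediate
10 | (2S,3S,5S)-5-acetoxy-2,3-dihydroxy-2-methylcyclohexan-1-one | O[C@H]1C[C@H](OC(C)=O)CC(=O)[C@@]1(C)O | intermediate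
11 | 2-methoxy-3,4-bis(methoxymethoxy)-6-methylbenzoyl chloride | COCOc1cc(C)c(C(=O)Cl)c(OC)c1OCOC | intermediate
12 | (1S,2S,5S)-5-acetoxy-2-hydroxy-2-methyl-3-oxocyclohexyl 2-methoxy-3,4-bis(methoxymethoxy)-6-methylbenzoate | COc1c(OCOC)c(OCOC)cc(C)c1C(=O)O[C@H]1C[C@H](OC(C)=O)CC(=O)[C@@]1(C)O | intermediate
13 | (1S,2S,5S)-2,5-dihydroxy-2-methyl-3-oxocyclohexyl 2-methoxy-3,4-bis(methoxymethoxy)-6-methylbenzoate | COc1c(OCOC)c(OCOC)cc(C)c1C(=O)O[C@H]1C[C@H](O)CC(=O)[C@@]1(C)O | intermediate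
14 | (1S,2S)-2-hydroxy-2-methyl-3,5-dioxocyclohexyl 2-methoxy-3,4-bis(methoxymethoxy)-6-methylbenzoate | COc1c(OCOC)c(OCOC)cc(C)c1C(=O)O[C@H]1CC(=O)CC(=O)[C@@]1(C)O | intermediate
15 | (1S,6S)-4-bromo-3,6-dihydroxy-6-methyl-5-oxocyclohex-3-en-1-yl 2-methoxy-3,4-bis(methoxymethoxy)-6-methylbenzoate | COc1c(OCOC)c(OCOC)cc(C)c1C(=O)O[C@H]1CC(O)=C(Br)C(=O)[C@@]1(C)O | intermediate
16 | (1S,6S)-4-bromo-6-hydroxy-6-methyl-5-oxo-3-[(trifluoromethanesulfonyl)oxy]cyclohex-3-en-1-yl 2-methoxy-3,4-bis(methoxymethoxy)-6-methylbenzoate | COc1c(OCOC)c(OCOC)cc(C)c1C(=O)O[C@H]1CC(OS(=O)(=O)C(F)(F)F)=C(Br)C(=O)[C@@]1(C)O | intermediate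
17 | (E)-pent-2-en-4-yn-1-ol | C#C/C=C/CO | starting material
18 | (1S,6S)-4-bromo-6-hydroxy-3-[(E)-5-hydroxypent-3-en-1-yn-1-yl]-6-methyl-5-oxocyclohex-3-en-1-yl 2-methoxy-3,4-bis(methoxymethoxy)-6-methylbenzoate | COc1c(OCOC)c(OCOC)cc(C)c1C(=O)O[C@H]1CC(C#C/C=C/CO)=C(Br)C(=O)[C@@]1(C)O | intermediate
19 | (1S,6S)-6-hydroxy-4-(hydroxymethyl)-3-[(E)-5-hydroxypent-3-en-1-yn-1-yl]-6-methyl-5-oxocyclohex-3-en-1-yl 2-methoxy-3,4-bis(methoxymethoxy)-6-methylbenzoate | COc1c(OCOC)c(OCOC)cc(C)c1C(=O)O[C@H]1CC(C#C/C=C/CO)=C(CO)C(=O)[C@@]1(C)O | intermediate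
20 | (6S,7S)-7-hydroxy-3-[(E)-3-hydroxyprop-1-en-1-yl]-7-methyl-8-oxo-5,6,7,8-tetrahydro-1H-isochromen-6-yl 2-methoxy-3,4-bis(methoxymethoxy)-6-methylbenzoate | COc1c(OCOC)c(OCOC)cc(C)c1C(=O)O[C@H]1CC2=C(COC(/C=C/CO)=C2)C(=O)[C@@]1(C)O | intermediate
21 | (6S,7S)-7-hydroxy-7-methyl-8-oxo-3-[(E)-3-oxoprop-1-en-1-yl]-5,6,7,8-tetrahydro-1H-isochromen-6-yl 2-methoxy-3,4-bis(methoxymethoxy)-6-methylbenzoate | COc1c(OCOC)c(OCOC)cc(C)c1C(=O)O[C@H]1CC2=C(COC(/C=C/C=O)=C2)C(=O)[C@@]1(C)O | intermediate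
22 | (E)-3-[(6S,7S)-7-hydroxy-6-{[2-methoxy-3,4-bis(methoxymethoxy)-6-methylbenzoyl]oxy}-7-methyl-8-oxo-5,6,7,8-tetrahydro-1H-isochromen-3-yl]prop-2-enoic acid | COc1c(OCOC)c(OCOC)cc(C)c1C(=O)O[C@H]1CC2=C(COC(/C=C/C(=O)O)=C2)C(=O)[C@@]1(C)O | intermediate
23 | (E)-3-[(6S,7S)-6-[(3,4-dihydroxy-2-methoxy-6-methylbenzoyl)oxy]-7-hydroxy-7-methyl-8-oxo-5,6,7,8-tetrahydro-1H-isochromen-3-yl]prop-2-enoic acid | COc1c(O)c(O)cc(C)c1C(=O)O[C@H]1CC2=C(COC(/C=C/C(=O)O)=C2)C(=O)[C@@]1(C)O | target

Total step count: 15 steps.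
Longest linear sequence: 13 steps (steps 1–4, then steps 7–15).

Steps most likely to fail

Step 13. The gold stage may be stalled by the tin bromide and arsine left from the coupling, or the alcohol may close in the 5‑exo mode onto C4. Fallback: from 18 the Stille coupling is run alone and alcohol 19 is isolated. Iodocyclisation of 19 (I2, NaHCO3, MeCN, 0 °C), an electrophile‑driven closure of the type that converts primary 2‑alkynyl benzylic alcohols into 4‑iodo‑1H‑isochromenes, should give (6S,7S)-7-hydroxy-3-[(E)-3-hydroxyprop-1-en-1-yl]-4-iodo-7-methyl-8-oxo-5,6,7,8-tetrahydro-1H-isochromen-6-yl 2-methoxy-3,4-bis(methoxymethoxy)-6-methylbenzoate F1. Palladium‑catalysed formate reduction (Pd(OAc)2, PPh3, HCO2Na, DMF, 60 °C) then removes the iodine and returns to the route at 20.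

Step 6. Osmylation may show poor facial selectivity, because the acetoxy group is homoallylic and small. Fallback: from 9, methanolysis (K2CO3, MeOH, 0 °C) gives (5S)-5-hydroxy-2-methylcyclohex-2-en-1-one F2, which is silylated (TBDPSCl, imidazole, DMF) to (5S)-5-[(tert-butyldiphenylsilyl)oxy]-2-methylcyclohex-2-en-1-one F3. The same osmylation on F3, with one face now shielded by the large silyloxy group, should give (2S,3S,5S)-5-[(tert-butyldiphenylsilyl)oxy]-2,3-dihydroxy-2-methylcyclohexan-1-one F4. Acylation with acid chloride 11 as in step 7 gives (1S,2S,5S)-5-[(tert-butyldiphenylsilyl)oxy]-2-hydroxy-2-methyl-3-oxocyclohexyl 2-methoxy-3,4-bis(methoxymethoxy)-6-methylbenzoate F5. HF·pyridine in THF removes the silyl group and returns to the route at 13, which also avoids the basic deacetylation of step 8.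

Step 8. Base may eliminate acetic acid from the β‑acetoxy ketone (E1cB) instead of cleaving the acetate. Fallback: from 12 the elimination is driven to completion (DBU, CH2Cl2, 0 °C) to give (1S,6S)-6-hydroxy-6-methyl-5-oxocyclohex-3-en-1-yl 2-methoxy-3,4-bis(methoxymethoxy)-6-methylbenzoate F6. Wacker–Tsuji oxidation of this enone (Na2PdCl4 cat., t-BuOOH, AcOH/H2O, 50 °C) installs the β‑carbonyl group and returns to the route at 14.

Further compounds
F1 | step 13 | (6S,7S)-7-hydroxy-3-[(E)-3-hydroxyprop-1-en-1-yl]-4-iodo-7-methyl-8-oxo-5,6,7,8-tetrahydro-1H-isochromen-6-yl 2-methoxy-3,4-bis(methoxymethoxy)-6-methylbenzoate | COc1c(OCOC)c(OCOC)cc(C)c1C(=O)O[C@H]1CC2=C(COC(/C=C/CO)=C2I)C(=O)[C@@]1(C)O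
F2 | step 6 | (5S)-5-hydroxy-2-methylcyclohex-2-en-1-one | O=C1C(C)=CC[C@H](O)C1
F3 | step 6 | (5S)-5-[(tert-butyldiphenylsilyl)oxy]-2-methylcyclohex-2-en-1-one | O=C1C(C)=CC[C@H](O[Si](c2ccccc2)(c2ccccc2)C(C)(C)C)C1
F4 | step 6 | (2S,3S,5S)-5-[(tert-butyldiphenylsilyl)oxy]-2,3-dihydroxy-2-methylcyclohexan-1-one | O[C@H]1C[C@H](O[Si](c2ccccc2)(c2ccccc2)C(C)(C)C)CC(=O)[C@@]1(C)O
F5 | step 6 | (1S,2S,5S)-5-[(tert-butyldiphenylsilyl)oxy]-2-hydroxy-2-methyl-3-oxocyclohexyl 2-methoxy-3,4-bis(methoxymethoxy)-6-methylbenzoate | COc1c(OCOC)c(OCOC)cc(C)c1C(=O)O[C@H]1C[C@H](O[Si](c2ccccc2)(c2ccccc2)C(C)(C)C)CC(=O)[C@@]1(C)O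
F6 | step 8 | (1S,6S)-6-hydroxy-6-methyl-5-oxocyclohex-3-en-1-yl 2-methoxy-3,4-bis(methoxymethoxy)-6-methylbenzoate | COc1c(OCOC)c(OCOC)cc(C)c1C(=O)O[C@H]1CC=CC(=O)[C@@]1(C)O
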